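**Retrosynthetic overview**
- The acid is unmasked last from a 2-(trimethylsilyl)ethyl ester; C12–C13 is cut by a Negishi coupling of a C12 alkylzinc with the (E)-enol triflate of a 2-(trimethylsilyl)ethyl acetoacetate, which fixes 13E.
- The 6β-acetate/7α-isovalerate pair comes from a new one-pot hetero-Prévost anti-diacyloxylation of a ring B 6,8-diene (sets C6 and C7 and places each ester).
- The 6,8-diene comes from the 7-oxo-8-ene (kinetic enol triflate, Pd/formate reduction), which comes from allylic oxidation of the Δ8 olefin.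
- The Δ8 C16 bicycle comes from (+)-sclareolide, which supplies C5 and C10.
- Ring order: rings A and B arrive together, already trans-fused, in sclareolide; no carbocycle is built, and only the lactone ring is opened (step 1).

Assumption: names use labdane numbering (C1–C20; α = face opposite the C10 methyl), all compounds belong to the normal (5S,10S) series of (+)-sclareolide, and dry silver 3-methylbutanoate is taken as a stock reagent (sodium 3-methylbutanoate plus AgNO3).

**Route**

Step 1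
Reactants: 1 (+)-sclareolide
Product: 2 methyl 13,14,15,16-tetranorlabd-8-en-12-oate
Conditions: conc. H2SO4, MeOH, 65 °C
Reagents that add atoms: methanol, CO
Why: Acid ionises the tertiary C8–O bond of the lactone, E1 loss of H9 gives the thermodynamically preferred tetrasubstituted Δ8 olefin and Fischer esterification caps the acid; no stereocentre is made and minor Δ7/Δ8(17) isomers are removed on AgNO3-impregnated silica.

Step 2
Reactants: 2 methyl 13,14,15,16-tetranorlabd-8-en-12-oate
Product: 3 13,14,15,16-tetranorlabd-8-en-12-ol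
Conditions: LiAlH4, THF, 0 °C
Reagents that add atoms: none
Why: Hydride reduction of the ester to the primary alcohol; the isolated tetrasubstituted alkene is inert.

Step 3
Reactants: 3 13,14,15,16-tetranorlabd-8-en-12-ol
Product: 4 12-(tert-butyldimethylsilyloxy)-13,14,15,16-tetranorlabd-8-ene
Conditions: TBSCl, imidazole, CH2Cl2, 23 °C
Reagents that add atoms: tert-butyldimethylsilyl chloride, CC(C)(C)[Si](C)(C)Cl
Why: Silyl ether formation masks the primary alcohol for the oxidative and basic steps that follow.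

Step 4
Reactants: 4 12-(tert-butyldimethylsilyloxy)-13,14,15,16-tetranorlabd-8-ene
Product: 5 12-(tert-butyldimethylsilyloxy)-13,14,15,16-tetranorlabd-8-en-7-one
Conditions: CrO3 (15 equiv), 3,5-dimethylpyrazole (15 equiv), CH2Cl2, −20 °C
Reagents that add atoms: chromium trioxide, O=[Cr](=O)=O
Why: Allylic oxidation with the CrO3–3,5-dimethylpyrazole complex (Salmond oxidation) turns the ring allylic CH2 at C7 into the enone, favoured over the chain CH2 at C11 (deactivated by the β-silyloxy group, crowded by C1/C10) and the C17 methyl.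

Step 5
Reactants: 5 12-(tert-butyldimethylsilyloxy)-13,14,15,16-tetranorlabd-8-en-7-one
Product: 7 12-(tert-butyldimethylsilyloxy)-13,14,15,16-tetranorlabda-6,8-dien-7-yl trifluoromethanesulfonate, via lithium dienolate 6 (not isolated)
Conditions: LiN(i-Pr)2 (1.1 equiv), THF, −78 °C; then PhNTf2, −78 → 0 °C; aq. NH4Cl
Reagents that add atoms: N-phenylbis(trifluoromethanesulfonimide), O=S(=O)(N(c1ccccc1)S(=O)(=O)C(F)(F)F)C(F)(F)F
Why: Kinetic α′-deprotonation of the enone at C6 gives the cross-conjugated enolate, and O-triflation gives the 2-triflyloxy-1,3-diene (enol triflate formation); no stereocentre is formed.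

Step 6
Reactants: 7 12-(tert-butyldimethylsilyloxy)-13,14,15,16-tetranorlabda-6,8-dien-7-yl trifluoromethanesulfonate
Product: 8 12-(tert-butyldimethylsilyloxy)-13,14,15,16-tetranorlabda-6,8-diene
Conditions: Pd(OAc)2 (5 mol%), PPh3 (10 mol%), HCO2H, Bu3N, DMF, 60 °C
Reagents that add atoms: none
Why: Palladium-catalysed formate reduction of the alkenyl triflate (Cacchi reduction) replaces OTf by H and gives the homoannular diene, which is used at once.

Step 7
Reactants: 8 12-(tert-butyldimethylsilyloxy)-13,14,15,16-tetranorlabda-6,8-diene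
Product: 11 6β-acetoxy-7α-(3-methylbutanoyloxy)-12-(tert-butyldimethylsilyloxy)-13,14,15,16-tetranorlabd-8-ene, via iodo acetate 9 (not isolated), via acetoxonium ion 10 (not isolated)
Conditions: AgOAc (1.05 equiv), I2 (1.0 equiv), PhMe, −20 °C, dark; then AgO2CCH2CHMe2 (2.5 equiv), 4 Å MS, 70 °C
Reagents that add atoms: silver acetate, CC(=O)[O-].[Ag+]; silver 3-methylbutanoate, CC(C)CC(=O)[O-].[Ag+]
Why: Proposed new method: a hetero-Prévost anti-diacyloxylation in which AcOI adds iodine to the diene terminus C6 from the open α face and acetate to the allyl cation at C7 anti (β), monovalent silver then removes iodide from C6 with backside participation of the 7β-acetate to give the cis β-fused acetoxonium ion, and 3-methylbutanoate opens that ion by SN2 at the allylic carbon C7 from the α face (trans-diaxial, Fürst–Plattner), so the acetyl group stays on O6 (6β, S) and the isovaleryl group ends on O7 (7α, S); the closest known reaction is the Prévost reaction (I2/silver carboxylate trans-diacyloxylation of alkenes), which delivers two identical esters.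

Step 8
Reactants: 11 6β-acetoxy-7α-(3-methylbutanoyloxy)-12-(tert-butyldimethylsilyloxy)-13,14,15,16-tetranorlabd-8-ene
Product: 12 6β-acetoxy-7α-(3-methylbutanoyloxy)-13,14,15,16-tetranorlabd-8-en-12-ol
Conditions: HF·pyridine, pyridine, THF, 0 → 23 °C
Reagents that add atoms: none
Why: Buffered fluoride desilylation frees the primary alcohol and leaves both esters and the C6/C7 centres untouched.

Step 9
Reactants: 12 6β-acetoxy-7α-(3-methylbutanoyloxy)-13,14,15,16-tetranorlabd-8-en-12-ol
Product: 13 6β-acetoxy-12-iodo-7α-(3-methylbutanoyloxy)-13,14,15,16-tetranorlabd-8-ene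
Conditions: I2, PPh3, imidazole, CH2Cl2, 0 °C
Reagents that add atoms: iodine, [I][I]
Why: Appel-type iodination of the primary alcohol by SN2 at C12; the stereocentres are remote and the esters are inert.

Step 10
Reactants: 14 2-(trimethylsilyl)ethanol; 15 2,2,6-trimethyl-4H-1,3-dioxin-4-one
Product: 17 2-(trimethylsilyl)ethyl 3-oxobutanoate, via acetylketene 16 (not isolated)
Conditions: xylenes, 140 °C (− acetone)
Reagents that add atoms: none
Why: Thermal retro-hetero-Diels–Alder of the dioxinone releases acetylketene, which acylates the alcohol (acetoacetylation).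

Step 11
Reactants: 17 2-(trimethylsilyl)ethyl 3-oxobutanoate
Product: 19 2-(trimethylsilyl)ethyl (E)-3-(trifluoromethanesulfonyloxy)but-2-enoate, via tetramethylammonium enolate 18 (not isolated)
Conditions: aq. Me4NOH (25%), hexanes, 5 °C; then Tf2O
Reagents that add atoms: trifluoromethanesulfonic anhydride, O=S(=O)(OS(=O)(=O)C(F)(F)F)C(F)(F)F
Why: O-triflation of the non-chelated, extended ammonium enolate gives the (E)-enol triflate (stereoselective enol triflate synthesis), which fixes the geometry that becomes 13E.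

Step 12
Reactants: 13 6β-acetoxy-12-iodo-7α-(3-methylbutanoyloxy)-13,14,15,16-tetranorlabd-8-ene; 19 2-(trimethylsilyl)ethyl (E)-3-(trifluoromethanesulfonyloxy)but-2-enoate
Product: 21 2-(trimethylsilyl)ethyl 6β-acetoxy-7α-(3-methylbutanoyloxy)labda-8,13E-dien-15-oate, via alkylzinc iodide 20 (not isolated)
Conditions: Zn dust (activated), LiCl, THF, 40 °C; then 19, Pd(PPh3)4 (5 mol%), THF, 50 °C
Reagents that add atoms: none
Why: LiCl-assisted zinc insertion into the primary iodide and Negishi cross-coupling with the alkenyl triflate form C12–C13 with retention of olefin geometry (13E); the organozinc tolerates all three esters.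

Step 13
Reactants: 21 2-(trimethylsilyl)ethyl 6β-acetoxy-7α-(3-methylbutanoyloxy)labda-8,13E-dien-15-oate
Product: 22 (5S,6S,7S,10S,13E)-6β-acetoxy-7α-(3-methylbutanoyloxy)labda-8,13-dien-15-oic acid (CNP0328312.2)
Conditions: Bu4NF (2 equiv), THF, 0 → 23 °C; then 0.5 M HCl
Reagents that add atoms: none
Why: Fluoride-induced β-elimination of the 2-(trimethylsilyl)ethyl ester frees the acid without hydrolysis, so the acetate, the allylic isovalerate and the 13E olefin are unchanged.

**Compound list**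
1 | (+)-sclareolide, (3aR,5aS,9aS,9bR)-3a,6,6,9a-tetramethyldecahydronaphtho[2,1-b]furan-2(1H)-one | C1C[C@@]3(C)OC(=O)C[C@@H]3[C@@]2(C)CCCC(C)(C)[C@H]12 | starting material
2 | methyl 13,14,15,16-tetranorlabd-8-en-12-oate | C1CC(C)=C(CC(=O)OC)[C@@]2(C)CCCC(C)(C)[C@H]12 | intermediate
3 | 13,14,15,16-tetranorlabd-8-en-12-ol | C1CC(C)=C(CCO)[C@@]2(C)CCCC(C)(C)[C@H]12 | intermediate
4 | 12-(tert-butyldimethylsilyloxy)-13,14,15,16-tetranorlabd-8-ene | C1CC(C)=C(CCO[Si](C)(C)C(C)(C)C)[C@@]2(C)CCCC(C)(C)[C@H]12 | intermediate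
5 | 12-(tert-butyldimethylsilyloxy)-13,14,15,16-tetranorlabd-8-en-7-one | C1C(=O)C(C)=C(CCO[Si](C)(C)C(C)(C)C)[C@@]2(C)CCCC(C)(C)[C@H]12 | intermediate
6 | lithium 12-(tert-butyldimethylsilyloxy)-13,14,15,16-tetranorlabda-6,8-dien-7-olate (cross-conjugated dienolate, not isolated) | C1=C(O[Li])C(C)=C(CCO[Si](C)(C)C(C)(C)C)[C@@]2(C)CCCC(C)(C)[C@H]12 | intermediate
7 | 12-(tert-butyldimethylsilyloxy)-13,14,15,16-tetranorlabda-6,8-dien-7-yl trifluoromethanesulfonate | C1=C(OS(=O)(=O)C(F)(F)F)C(C)=C(CCO[Si](C)(C)C(C)(C)C)[C@@]2(C)CCCC(C)(C)[C@H]12 | intermediate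
8 | 12-(tert-butyldimethylsilyloxy)-13,14,15,16-tetranorlabda-6,8-diene | C1=CC(C)=C(CCO[Si](C)(C)C(C)(C)C)[C@@]2(C)CCCC(C)(C)[C@H]12 | intermediate
9 | 7β-acetoxy-6α-iodo-12-(tert-butyldimethylsilyloxy)-13,14,15,16-tetranorlabd-8-ene (not isolated) | I[C@H]1[C@H](OC(C)=O)C(C)=C(CCO[Si](C)(C)C(C)(C)C)[C@@]2(C)CCCC(C)(C)[C@H]12 | intermediate
10 | 6β,7β-fused 2-methyl-1,3-dioxolan-2-ylium (acetoxonium) ion of the 12-(tert-butyldimethylsilyloxy)-13,14,15,16-tetranorlabd-8-ene core, 3-methylbutanoate counter-ion (not isolated) | C[C+]3O[C@@H]1[C@H](O3)C(C)=C(CCO[Si](C)(C)C(C)(C)C)[C@@]2(C)CCCC(C)(C)[C@H]12.CC(C)CC(=O)[O-] | intermediate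
11 | 6β-acetoxy-7α-(3-methylbutanoyloxy)-12-(tert-butyldimethylsilyloxy)-13,14,15,16-tetranorlabd-8-ene | CC(=O)O[C@@H]1[C@@H](OC(=O)CC(C)C)C(C)=C(CCO[Si](C)(C)C(C)(C)C)[C@@]2(C)CCCC(C)(C)[C@H]12 | intermediate
12 | 6β-acetoxy-7α-(3-methylbutanoyloxy)-13,14,15,16-tetranorlabd-8-en-12-ol | CC(=O)O[C@@H]1[C@@H](OC(=O)CC(C)C)C(C)=C(CCO)[C@@]2(C)CCCC(C)(C)[C@H]12 | intermediate
13 | 6β-acetoxy-12-iodo-7α-(3-methylbutanoyloxy)-13,14,15,16-tetranorlabd-8-ene | CC(=O)O[C@@H]1[C@@H](OC(=O)CC(C)C)C(C)=C(CCI)[C@@]2(C)CCCC(C)(C)[C@H]12 | intermediate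
14 | 2-(trimethylsilyl)ethanol | C[Si](C)(C)CCO | starting material
15 | 2,2,6-trimethyl-4H-1,3-dioxin-4-one | CC1=CC(=O)OC(C)(C)O1 | starting material
16 | acetylketene (not isolated) | CC(=O)C=C=O | intermediate
17 | 2-(trimethylsilyl)ethyl 3-oxobutanoate | CC(=O)CC(=O)OCC[Si](C)(C)C | intermediate
18 | tetramethylammonium (E)-enolate of 17 (not isolated) | C/C([O-])=C\C(=O)OCC[Si](C)(C)C.C[N+](C)(C)C | intermediate
19 | 2-(trimethylsilyl)ethyl (E)-3-(trifluoromethanesulfonyloxy)but-2-enoate | C/C(OS(=O)(=O)C(F)(F)F)=C\C(=O)OCC[Si](C)(C)C | intermediate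
20 | [6β-acetoxy-7α-(3-methylbutanoyloxy)-13,14,15,16-tetranorlabd-8-en-12-yl]zinc iodide (not isolated) | CC(=O)O[C@@H]1[C@@H](OC(=O)CC(C)C)C(C)=C(CC[Zn]I)[C@@]2(C)CCCC(C)(C)[C@H]12 | intermediate
21 | 2-(trimethylsilyl)ethyl 6β-acetoxy-7α-(3-methylbutanoyloxy)labda-8,13E-dien-15-oate | CC(=O)O[C@@H]1[C@@H](OC(=O)CC(C)C)C(C)=C(CC/C(C)=C/C(=O)OCC[Si](C)(C)C)[C@@]2(C)CCCC(C)(C)[C@H]12 | intermediate
22 | (5S,6S,7S,10S,13E)-6β-acetoxy-7α-(3-methylbutanoyloxy)labda-8,13-dien-15-oic acid | CC(=O)O[C@@H]1[C@@H](OC(=O)CC(C)C)C(C)=C(CC/C(C)=C/C(=O)O)[C@@]2(C)CCCC(C)(C)[C@H]12 | target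

**Totals**
Total step count: 13. Longest linear sequence: 11 steps (steps 1–9, 12 and 13, from 1); steps 10 and 11 make the coupling partner.

**Three steps most likely to fail**

Step 7 (the proposed new step). Possible failures are acyl scrambling between the two silver carboxylates, 1,4-addition or elimination on the diene, and slow acetoxonium closure at the hindered C6. The fallback uses known chemistry, sets out from 5 and comes back at 11, bypassing 7 and 8. Enone 5 is deprotonated to the lithium dienolate 6 (LiN(i-Pr)2, THF, −78 °C) and brominated with NBS on the open α face to give 6α-bromo-12-(tert-butyldimethylsilyloxy)-13,14,15,16-tetranorlabd-8-en-7-one F7. Luche reduction (NaBH4, CeCl3·7H2O, MeOH, −40 °C; hydride from the α face) gives the trans-bromohydrin 6α-bromo-12-(tert-butyldimethylsilyloxy)-13,14,15,16-tetranorlabd-8-en-7β-ol F8. K2CO3 in MeOH closes it to 6β,7β-epoxy-12-(tert-butyldimethylsilyloxy)-13,14,15,16-tetranorlabd-8-ene F9 (the classical bromoketone, trans-bromohydrin, β-epoxide sequence). Neat 3-methylbutanoic acid at 25 °C opens the vinyl epoxide at the allylic carbon C7 with inversion to give 6β-hydroxy-7α-(3-methylbutanoyloxy)-12-(tert-butyldimethylsilyloxy)-13,14,15,16-tetranorlabd-8-ene F10. Ac2O, DMAP and Et3N then acetylate the hindered 6β-hydroxyl to give 11.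

Step 4 (allylic oxidation). Oxidation at C11 or C17 could compete with C7. The fallback places the oxygen at C7 by an ene-type oxidation of the exocyclic isomer; it sets out from 1 and comes back at 5. LiAlH4 in THF reduces 1 to 13,14,15,16-tetranorlabdane-8α,12-diol F1. TBSCl and imidazole give 12-(tert-butyldimethylsilyloxy)-13,14,15,16-tetranorlabdan-8α-ol F2. SOCl2 and pyridine (CH2Cl2, −78 °C) dehydrate it mainly to 12-(tert-butyldimethylsilyloxy)-13,14,15,16-tetranorlabd-8(17)-ene F3. SeO2 (cat.) with t-BuOOH hydroxylates the ring allylic CH2 to give 12-(tert-butyldimethylsilyloxy)-13,14,15,16-tetranorlabd-8(17)-en-7α-ol F4. Dess–Martin periodinane gives 12-(tert-butyldimethylsilyloxy)-13,14,15,16-tetranorlabd-8(17)-en-7-one F5. RhCl3·3H2O (cat., EtOH, 70 °C) moves the exocyclic double bond into the ring to give 5.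

Step 5 (kinetic enol triflate). The axial 6β-H is crowded by the C10 and C4 methyls, so γ-deprotonation at C11 could compete and lead to the wrong diene. The fallback is a Shapiro reaction; it sets out from 5 and comes back at 8, bypassing 7. TsNHNH2 (EtOH, cat. AcOH, 70 °C) gives 12-(tert-butyldimethylsilyloxy)-13,14,15,16-tetranorlabd-8-en-7-one (E)-p-toluenesulfonylhydrazone F6. MeLi (3 equiv, Et2O, 0 → 25 °C; Shapiro reaction as used for enone tosylhydrazones) removes the syn α′ proton at C6, expels sulfinate and N2, and protonation of the alkenyllithium on work-up gives diene 8.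

**Further compounds**
F1 | step 4 | 13,14,15,16-tetranorlabdane-8α,12-diol | C1C[C@@](C)(O)[C@H](CCO)[C@@]2(C)CCCC(C)(C)[C@H]12
F2 | step 4 | 12-(tert-butyldimethylsilyloxy)-13,14,15,16-tetranorlabdan-8α-ol | C1C[C@@](C)(O)[C@H](CCO[Si](C)(C)C(C)(C)C)[C@@]2(C)CCCC(C)(C)[C@H]12
F3 | step 4 | 12-(tert-butyldimethylsilyloxy)-13,14,15,16-tetranorlabd-8(17)-ene | C1CC(=C)[C@H](CCO[Si](C)(C)C(C)(C)C)[C@@]2(C)CCCC(C)(C)[C@H]12
F4 | step 4 | 12-(tert-butyldimethylsilyloxy)-13,14,15,16-tetranorlabd-8(17)-en-7α-ol | C1[C@@H](O)C(=C)[C@H](CCO[Si](C)(C)C(C)(C)C)[C@@]2(C)CCCC(C)(C)[C@H]12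
F5 | step 4 | 12-(tert-butyldimethylsilyloxy)-13,14,15,16-tetranorlabd-8(17)-en-7-one | C1C(=O)C(=C)[C@H](CCO[Si](C)(C)C(C)(C)C)[C@@]2(C)CCCC(C)(C)[C@H]12
F6 | step 5 | 12-(tert-butyldimethylsilyloxy)-13,14,15,16-tetranorlabd-8-en-7-one (E)-p-toluenesulfonylhydrazone | C1/C(=N\NS(=O)(=O)c3ccc(C)cc3)C(C)=C(CCO[Si](C)(C)C(C)(C)C)[C@@]2(C)CCCC(C)(C)[C@H]12
F7 | step 7 | 6α-bromo-12-(tert-butyldimethylsilyloxy)-13,14,15,16-tetranorlabd-8-en-7-one | Br[C@H]1C(=O)C(C)=C(CCO[Si](C)(C)C(C)(C)C)[C@@]2(C)CCCC(C)(C)[C@H]12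
F8 | step 7 | 6α-bromo-12-(tert-butyldimethylsilyloxy)-13,14,15,16-tetranorlabd-8-en-7β-ol | Br[C@H]1[C@H](O)C(C)=C(CCO[Si](C)(C)C(C)(C)C)[C@@]2(C)CCCC(C)(C)[C@H]12
F9 | step 7 | 6β,7β-epoxy-12-(tert-butyldimethylsilyloxy)-13,14,15,16-tetranorlabd-8-ene | O3[C@@H]1[C@H]3C(C)=C(CCO[Si](C)(C)C(C)(C)C)[C@@]2(C)CCCC(C)(C)[C@H]12
F10 | step 7 | 6β-hydroxy-7α-(3-methylbutanoyloxy)-12-(tert-butyldimethylsilyloxy)-13,14,15,16-tetranorlabd-8-ene | O[C@@H]1[C@@H](OC(=O)CC(C)C)C(C)=C(CCO[Si](C)(C)C(C)(C)C)[C@@]2(C)CCCC(C)(C)[C@H]12
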